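The target is what you sell, so the question for the next series is whether charging more partner buys a cleaner product as well as more of it.

| flask | substrate | partner | remark | time |
|---|---|---|---|---|
| red | 1.2 M | 0.22 M | run made earlier |  |
| grey | 1.2 M | 1.1 M | run made earlier |  |
| north-west | 1.2 M | 0.150 M |  | 1.0 h |
| east | 1.2 M | 0.200 M |  | 1.0 h |
| south-west | 1.2 M | 0.300 M |  | 1.0 h |
| north | 1.2 M | 0.500 M |  | 1.0 h |
| south | 1.2 M | 0.800 M |  | 1.0 h |

| run | time / min | target / % | side product / % |
|---|---|---|---|
| red | 6.00 | 0.1 | 0.4 |
| red | 12.0 | 0 | 0 |
| red | 20.0 | 0.3 | 1.0 |
| red | 25.0 | 0 | 0 |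
| red | 30.0 | 2.5 | 0.5 |
| red | 40.0 | 2.3 | 1.3 |
| grey | 3.00 | 0.3 | 0.6 |
| grey | 5.00 | 0 | 0 |
| grey | 8.00 | 0.9 | 1.4 |
| grey | 12.0 | 2.2 | 0 |
| grey | 20.0 | 2.9 | 0 |
| grey | 30.0 | 7.7 | 0.9 |
| grey | 40.0 | 11.0 | 1.1 |

(scatter of a reading: 1 percentage point)

1. share of target in all that became target or side product for north-west, east, south-west, north, south, in this order
2. how the row runs (hardly changes / falls, then rises / rises, then falls / falls all the way / rises all the way)

- "hardly changes" means that all values lie within two and a half points (for a concentration: within two and a half percent of the largest)

From the red run to the grey run, partner rises by a factor of 5.00, and the target read at 40.0 min rises by a factor of 4.78. The side product stands near the scatter in both runs, so take the two latest grey readings, where the target is largest. At 30.0 min and 40.0 min the target sums to 18.7% and the side product to 2.00%. That gives S = 9.35, the target formed per unit of side product, which is a selectivity ratio. The share asked for is S/(S+1), or 90.3%.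

This S is rough, since each side-product reading carries a scatter of 1 percentage point. Carried to the red run, it puts the side product at 0.246% at 40.0 min. The reading is 1.3%, a gap of 1.1 points, about one scatter, so the red run can't reject it. My reckoning is that S holds at each charge and the row stays flat near 90.3%. I would therefore choose the partner charge for the amount of target and expect no gain in share from it.

The forecast differs: it says the side product “seems independent of partner”, and it puts the share of target at 68% in the north-west flask and at 92% in the south flask, so that the row rises all the way.

The flasks give 89.6%, 89.6%, 89.6%, 89.6% and 89.7%: the row hardly changes.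

    substrate → intermediate A (k = 0.00126 /s)
    partner + intermediate A ⇌ intermediate B (K = 14.0 /M, k = 0.00225 /M/s)
    intermediate B → intermediate C (k = 3.58 × 10⁻⁴ /s)
    intermediate B ⇌ intermediate D (K = 0.350, k = 5.43 × 10⁻⁴ /s)
    intermediate D → side product (k = 8.97 × 10⁻⁵ /s)
    intermediate C → target (k = 0.00153 /s)
    substrate → decomposition product (k = 6.32 × 10⁻⁷ /s)
    intermediate C → decomposed reagent (k = 7.36 × 10⁻⁴ /s)

In the north-west flask, the midpoint of the turnover of substrate to intermediate A fell at 0.150 h, and intermediate A stood at 78.5% at 0.500 h. In the same north-west flask, the midpoint of the turnover of intermediate B to intermediate C came later, at 0.529 h. The north-west share corresponds to S = 8.62, against the carried 9.35. In the south flask at 10.0 h, the target of 41.6% divided by the carried S gives 4.45% of side product, and the flask holds 5.10%.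

(All runs were computed with made-up constants; noise was put on by code.)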